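## Retrosynthetic overview

1. C11–OAc comes last, by lipase-catalysed regioselective acetylation of triol 20 (primary allylic OH over secondary 7-OH and tertiary 8-OH).
2. 7β-OH comes from 8α-OH-directed reduction of dienone 19; C11 from Stille hydroxymethylation of dienyl triflate 17; C5=C6 from selenoxide elimination of the 7-ketone.
3. The C8 carbinol comes from β-face epoxidation of the C7=C8 allylic alcohol, then epoxide opening with inversion at C8 assisted by the 10-O-isovalerate.
4. The cyclopentene ring (formed second) comes from a phosphine-catalysed [3+2] annulation of an allenoate onto pyranone 4, anti to the C1 acyloxy group (sets C9).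
5. The pyran ring (formed first) comes from Achmatowicz oxidation of furfuryl alcohol; C1 is set by an isothiourea-catalysed dynamic kinetic acylation that installs the C1 isovalerate directly.

Conventions: iridoid numbering is used for all bicyclic compounds: C1 (acetal CH), O2, C3, C4, C5, C6, C7, C8, C9 (ring-fusion CH next to C1), C10 (CH2 on C8), C11 (CH2 on C4). β is the face carrying H-9. The target is (1S,7S,8R,9S): 1β-O-isovaleryl, 7β-OH, 8α-OH, 8β-CH2O-isovaleryl, H-9β. iVal = 3-methylbutanoyl.

Assumptions: (S)-BTM is taken to give the (S)-ester in step 2, by analogy with isothiourea-catalysed acylations of related lactols; if the sense is opposite, use (R)-BTM (both are commercial). Allenoate 7 is made in one step rather than bought.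

## Route

**Step 1**
Reactants: 1, furfuryl alcohol
Product: 2, (±)-6-hydroxy-2H-pyran-3(6H)-one (stereolabile lactol)
Conditions: NBS, NaHCO3, NaOAc, THF/H2O 4:1, 0 °C
Reagents that add atoms: water, O
Why: Achmatowicz oxidative ring expansion gives the pyranone whose hemiacetal carbon (future C1) is racemic and freely epimerising, which the next step exploits.

**Step 2**
Reactants: 2; 3, isovaleric (3-methylbutanoic) anhydride
Product: 4, (S)-5-oxo-5,6-dihydro-2H-pyran-2-yl 3-methylbutanoate [(S)-6-isovaleryloxy-2H-pyran-3(6H)-one]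
Conditions: (S)-BTM (benzotetramisole, 5 mol %), 3 (1.2 equiv), toluene, 0 °C, no amine base
Reagents that add atoms: 3, CC(C)CC(=O)OC(=O)CC(C)C
Why: Chiral isothiourea acyl-transfer catalysis run as a dynamic kinetic resolution (the lactol mutarotates faster than the slow enantiomer is acylated) sets C1 as S and installs the final C1 ester; omitting amine base avoids 3-oxidopyrylium formation.

**Step 3**
Reactants: 5, tert-butyl (triphenylphosphoranylidene)acetate; 6, acetyl chloride
Product: 7, tert-butyl buta-2,3-dienoate
Conditions: Et3N, CH2Cl2, 0 °C → rt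
Reagents that add atoms: 6, CC(Cl)=O (supplies the CH2=C unit)
Why: Wittig olefination of ketene generated in situ from acetyl chloride is the standard allenoate synthesis.

**Step 4**
Reactants: 4; 7
Product: 8, tert-butyl (1S,5S,9S)-1β-isovaleryloxy-4-oxo-cyclopenta[c]pyran-7-ene-10-oate: cis-fused bicycle with C4 ketone, C3H2, C6H2, C7=C8–CO2tBu, H-5β, H-9β
Conditions: PPh3 (20 mol %), toluene, 80 °C
Reagents that add atoms: 7, C=C=CC(=O)OC(C)(C)C (all atoms incorporated)
Why: Lu phosphine-catalysed [3+2] annulation: the allenoate α-carbon adds to the enone β-carbon (C9) anti to the pseudoaxial 1-acyloxy group and the ring closes on the same face, giving the cis-fused cyclopentene with H-9 β (C5 is set only temporarily).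

**Step 5**
Reactants: 8
Product: 9, C3=C4 enol triflate of 8 (4-OTf; Δ3,4 and Δ7,8; H-5β, H-9β)
Conditions: KHMDS (1.05 equiv), THF, −78 °C; then PhNTf2, −78 → −20 °C
Reagents that add atoms: PhNTf2, O=S(=O)(N(c1ccccc1)S(=O)(=O)C(F)(F)F)C(F)(F)F
Why: Kinetic deprotonation at the unhindered, oxygen-activated C3H2 (more acidic than the enoate γ-H or ester α-H) and O-triflation masks the C4 ketone as an oxidant- and acid-stable handle for C11.

**Step 6**
Reactants: 9
Product: 10, the C10 carboxylic acid (C7=C8–CO2H)
Conditions: TFA/CH2Cl2 1:4, 0 °C → rt (no silane scavenger)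
Reagents that add atoms: none
Why: Acidolysis of the tert-butyl ester (loss of isobutene) leaves the acyloxy acetal, the isovalerate and the deactivated enol triflate untouched.

**Step 7**
Reactants: 10
Product: 11, the allylic alcohol (C7=C8–CH2OH)
Conditions: i-BuOCOCl, N-methylmorpholine, THF, −15 °C; then NaBH4, THF/MeOH, −15 → 0 °C
Reagents that add atoms: none
Why: Mixed-anhydride activation followed by borohydride reduction converts the acid to the alcohol without the strong hydride that would cleave the C1 isovalerate.

**Step 8**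
Reactants: 11
Product: 12, the 7β,8β-epoxy alcohol (epoxide oxygen on the β face, CH2OH on C8)
Conditions: VO(acac)2 (5 mol %), t-BuOOH (1.5 equiv, decane), CH2Cl2, 0 °C → rt
Reagents that add atoms: tert-butyl hydroperoxide, CC(C)(C)OO
Why: Hydroxyl-directed vanadium-catalysed epoxidation touches only the allylic-alcohol alkene (not the enol triflate) and delivers oxygen to the convex β face of the cis-fused bicycle.

**Step 9**
Reactants: 12; 3
Product: 13, the 10-O-isovalerate of epoxide 12
Conditions: 3 (1.3 equiv), DMAP (0.1 equiv), pyridine, CH2Cl2, 0 °C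
Reagents that add atoms: 3, CC(C)CC(=O)OC(=O)CC(C)C
Why: DMAP-catalysed acylation of the only free (primary) hydroxyl installs the C10 ester and the neighbouring group needed for the next step.

**Step 10**
Reactants: 13
Product: 14, the 7β,8α-diol 10-O-isovalerate (8β-CH2O-iVal; 4-OTf, Δ3,4, H-5β, H-9β)
Conditions: BF3·OEt2 (1.0 equiv), CH2Cl2, −78 → −40 °C; H2O/THF quench at 0 °C; then PPTS (cat.), CH2Cl2, rt to move any 8-O-acyl isomer to the primary 10-O-ester
Reagents that add atoms: water, O
Why: Anchimerically assisted epoxide opening: the ester carbonyl attacks tertiary C8 in 5-exo fashion from the α face (inversion) to give a 1,3-dioxolan-2-ylium ion that water hydrolyses, so C8 becomes 8α-O/10β and the epoxide oxygen stays as 7β-OH.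

**Step 11**
Reactants: 14
Product: 15, the 7-ketone (8α-OH, 8β-CH2O-iVal)
Conditions: Dess–Martin periodinane, NaHCO3, CH2Cl2, 0 °C → rt
Reagents that add atoms: none
Why: Selective oxidation of the only secondary alcohol gives a ketone that can enolise only toward C6, because C8 is quaternary.

**Step 12**
Reactants: 15
Product: 16, the 6β-phenylseleno-7-ketone with 8-O-TMS
Conditions: TMSOTf (2.5 equiv), Et3N (4 equiv), CH2Cl2, 0 °C; NaHCO3 work-up; then PhSeCl (1.1 equiv), CH2Cl2, −78 °C
Reagents that add atoms: TMSOTf, C[Si](C)(C)OS(=O)(=O)C(F)(F)F; PhSeCl, Cl[Se]c1ccccc1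
Why: Soft enolisation (which leaves the esters alone) gives the C6=C7 silyl enol ether and silylates 8-OH, and the enol ether is selenenylated from the convex β face, syn to H-5.

**Step 13**
Reactants: 16
Product: 17, the dienyl triflate enone: Δ3,4 (4-OTf), Δ5,6, 7-oxo, 8α-OH, 8β-CH2O-iVal, 1β-O-iVal, H-9β
Conditions: 30% H2O2, pyridine (2 equiv), CH2Cl2, 0 °C → rt; then HF·pyridine/pyridine, THF, 0 °C (removes 8-O-TMS)
Reagents that add atoms: none
Why: Reich selenoxide syn-elimination can only use H-5 (C7 is a carbonyl), so the C5=C6 double bond forms regiospecifically; the temporary C5 stereocentre is erased by design.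

**Step 14**
Reactants: 17; 18, (tributylstannyl)methanol
Product: 19, the 4-(hydroxymethyl) dienone (11-OH, Δ3,4, Δ5,6, 7-oxo, 8α-OH)
Conditions: Pd(PPh3)4 (10 mol %), LiCl (3 equiv), 1,4-dioxane, 85 °C
Reagents that add atoms: 18, CCCC[Sn](CCCC)(CCCC)CO
Why: Stille coupling of the electron-poor dienyl triflate introduces C11 as CH2OH under neutral conditions, at the stage where the push–pull dienone makes the ring system most robust.

**Step 15**
Reactants: 19
Product: 20, the triol (11-OH, 7β-OH, 8α-OH), i.e. 11-O-deacetyl target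
Conditions: Me4NBH(OAc)3 (4 equiv), MeCN/AcOH 4:1, −30 °C; cold aq. NaHCO3/Rochelle salt quench
Reagents that add atoms: none
Why: Evans–Saksena hydroxyl-directed reduction: the borohydride bound to 8α-OH delivers hydride intramolecularly to the α face of C7, giving the trans-diol (7β-OH, 7S) with 1,2-selectivity and no ester cleavage.

**Step 16**
Reactants: 20; 21, vinyl acetate
Product: 22, the target
Conditions: immobilised Candida antarctica lipase B (a lipase; Novozym 435), 21 (5 equiv), MTBE, 4 Å MS, 25 °C
Reagents that add atoms: 21, C=COC(C)=O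
Why: Lipase-catalysed irreversible transesterification acetylates only the unhindered primary allylic 11-OH, leaving the secondary 7-OH and tertiary 8-OH free, under neutral conditions that the acid- and base-labile diene acyl-acetal tolerates.

## Compound list

1 | furfuryl alcohol | OCc1ccco1 | starting material
2 | (±)-6-hydroxy-2H-pyran-3(6H)-one | O=C1COC(O)C=C1 | intermediate
3 | isovaleric anhydride | CC(C)CC(=O)OC(=O)CC(C)C | starting material
4 | (S)-6-isovaleryloxy-2H-pyran-3(6H)-one | O=C1CO[C@@H](OC(=O)CC(C)C)C=C1 | intermediate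
5 | tert-butyl (triphenylphosphoranylidene)acetate | CC(C)(C)OC(=O)C=P(c1ccccc1)(c1ccccc1)c1ccccc1 | starting material
6 | acetyl chloride | CC(Cl)=O | starting material
7 | tert-butyl buta-2,3-dienoate | C=C=CC(=O)OC(C)(C)C | intermediate
8 | [3+2] adduct: 4-oxo, Δ7,8, 10-CO2tBu, 1β-O-iVal, H-5β, H-9β | O=C1CO[C@@H](OC(=O)CC(C)C)[C@H]2[C@@H]1CC=C2C(=O)OC(C)(C)C | intermediate
9 | C3=C4 enol triflate of 8 | O=S(=O)(OC1=CO[C@@H](OC(=O)CC(C)C)[C@H]2[C@@H]1CC=C2C(=O)OC(C)(C)C)C(F)(F)F | intermediate
10 | C10 carboxylic acid | O=S(=O)(OC1=CO[C@@H](OC(=O)CC(C)C)[C@H]2[C@@H]1CC=C2C(=O)O)C(F)(F)F | intermediate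
11 | C10 allylic alcohol | O=S(=O)(OC1=CO[C@@H](OC(=O)CC(C)C)[C@H]2[C@@H]1CC=C2CO)C(F)(F)F | intermediate
12 | 7β,8β-epoxy alcohol | O=S(=O)(OC1=CO[C@@H](OC(=O)CC(C)C)[C@H]2[C@@H]1C[C@@H]3O[C@]23CO)C(F)(F)F | intermediate
13 | 7β,8β-epoxy 10-O-isovalerate | O=S(=O)(OC1=CO[C@@H](OC(=O)CC(C)C)[C@H]2[C@@H]1C[C@@H]3O[C@]23COC(=O)CC(C)C)C(F)(F)F | intermediate
14 | 7β,8α-diol 10-O-isovalerate | O=S(=O)(OC1=CO[C@@H](OC(=O)CC(C)C)[C@H]2[C@@H]1C[C@H](O)[C@]2(O)COC(=O)CC(C)C)C(F)(F)F | intermediate
15 | 7-ketone, 8α-OH | O=S(=O)(OC1=CO[C@@H](OC(=O)CC(C)C)[C@H]2[C@@H]1CC(=O)[C@]2(O)COC(=O)CC(C)C)C(F)(F)F | intermediate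
16 | 6β-phenylseleno-7-ketone, 8-O-TMS | O=S(=O)(OC1=CO[C@@H](OC(=O)CC(C)C)[C@H]2[C@@H]1[C@H]([Se]c3ccccc3)C(=O)[C@]2(O[Si](C)(C)C)COC(=O)CC(C)C)C(F)(F)F | intermediate
17 | dienyl triflate enone (Δ3,4, Δ5,6, 7-oxo, 8α-OH) | O=S(=O)(OC1=CO[C@@H](OC(=O)CC(C)C)[C@H]2C1=CC(=O)[C@]2(O)COC(=O)CC(C)C)C(F)(F)F | intermediate
18 | (tributylstannyl)methanol | CCCC[Sn](CCCC)(CCCC)CO | starting material
19 | 4-(hydroxymethyl) dienone | OCC1=CO[C@@H](OC(=O)CC(C)C)[C@H]2C1=CC(=O)[C@]2(O)COC(=O)CC(C)C | intermediate
20 | triol (11-O-deacetyl target) | OCC1=CO[C@@H](OC(=O)CC(C)C)[C@H]2C1=C[C@H](O)[C@]2(O)COC(=O)CC(C)C | intermediate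
21 | vinyl acetate | C=COC(C)=O | starting material
22 | target, (1S,7S,8R,9S) | CC(=O)OCC1=CO[C@@H](OC(=O)CC(C)C)[C@H]2C1=C[C@H](O)[C@]2(O)COC(=O)CC(C)C | target

## Step count and risks

Total steps: 16. Longest linear sequence: 15 (steps 1, 2, 4–16; step 3 is a one-step side branch).

Steps most likely to fail:

- **Step 10 (ester-assisted epoxide opening).** Risks are Meinwald rearrangement, Lewis-acid ionisation of the C1 acyl acetal, or an ester left on O8. Fallback: open the free epoxy alcohol 12 with water under dilute Brønsted acid (attack at tertiary C8, same inversion) to the 7β,8α,10-triol, then acylate only the primary 10-OH (lipase with isovaleric anhydride, or isovaleryl chloride/collidine at −78 °C).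
- **Step 14 (Stille hydroxymethylation).** Risks are slow transfer of the CH2OH group and heat or base sensitivity of enone 17. Fallback: Pd-catalysed reductive carbonylation of 17 (CO with a tin or silicon hydride) to the C11 aldehyde, then one hydride step that reduces both the C11 aldehyde and the C7 ketone to give 20.
- **Step 15 (directed reduction).** Risks are low reactivity of the vinylogous ketone in 19 and acid lability of 20. Fallback: reorder the end game: run the 8-OH-directed reduction on triflate 17, where the ketone is more electrophilic and the product less acid-labile, and install C11 afterwards by cross-coupling on the diol triflate.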